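## The problem

CNP0601265.1 (39) is a prodelphinidin dimer: two (2R,3R)-epigallocatechin units joined from C4 of the upper unit to C8 of the lower one, with the 4R (4β) configuration, so the upper ring C is 2,3-cis and 3,4-trans. The upper 3-hydroxyl carries a galloyl ester. A second gallic acid bridges the molecule: its O3 is an aryl ether on C2' of the upper ring B and its carboxyl esterifies the lower 3-hydroxyl, closing a 16-membered lactone through upper C2–C3–C4 and lower C8–C8a–O1–C2–C3. Of the five stereocentres, the two of the lower unit can be bought as (−)-epigallocatechin (1), but they are too far from C8 to steer the new centre at upper C4, which therefore needs a chiral catalyst. Once C4 exists it can help a reagent to place the C2–C3 oxygen, and the cis relation at C2/C3 is best secured by a stereospecific event rather than by equilibration. The interflavan bond is acid-labile, the gallate and lactone are base-labile, and the free pyrogallol and phloroglucinol rings are oxidation-prone, so all fifteen phenols must travel as benzyl ethers and both esters of the finished molecule must be made late. The enabling feature is upper ring A: a 1,3,5-trioxygenated benzene whose only carbon substituent sits at C4a and whose two ortho oxygens are equivalent until ring C closes. It is the aromatised form of a three-acetate poly-β-carbonyl chain attached to C4, and either ortho hydroxyl can later become O1.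

## Retrosynthesis

Target 39 is traced back to its pentadeca-O-benzyl ether 38 by cutting fifteen O–benzyl bonds. No other phenol protection is removed under neutral conditions that spare the gallate, the lactone and the interflavan bond. The forward reaction only has to be a hydrogenolysis that leaves the benzylic C2–O1 and C4–C8 bonds alone.

The macrocycle of 38 is opened at the lactone C–O bond between the bridging carboxyl and the lower O3, giving seco acid 37. Closing the ring at the diaryl ether or at the interflavan bond would ask a hindered C–O or C–C coupling to work at high dilution; an ester closure is the mildest of the three. The forward step must acylate one axial secondary hydroxyl in a 16-membered ring closure.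

Seco acid 37 comes from diester 35 by unmasking a tert-butyl ester and a silyl ether. Cutting the upper gallate ester of 35 gives alcohol 33 and the commercial acid 34. The gallate goes on before the lactone is closed so that each acylation meets a single free hydroxyl.

Alcohol 33 is the dibenzyl ether of triol 32, and ring C of 32 is cut at O1–C2. This leads to epoxy triol 31 and its silylated form 30, and from there to Z-alkene 29. A cut at C4–C4a or C4–C8 (cation chemistry) would leave regio- and stereochemistry at C4 to chance. The O1–C2 cut turns a cis-epoxide into the 2,3-cis flavanol by inversion at the benzylic carbon, and because ring A is symmetric no regiochemical question arises. Alkene 29 is the tris-silyl ether of phloroglucinol 28, which arises from ester 26 by hydrolysis and decarboxylation (through acid 27); 26 is the semihydrogenation product of alkyne 25. The forward steps must deliver oxygen to one face of a hindered Z-alkene and keep the opening 6-endo.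

Benzoate 25 is cut in ring A, between the ester-bearing carbon and the carbonyl carbon next to C4a, to give the open-chain 2-substituted dimethyl 3,5-dioxoheptanedioate 24. This is the key simplification: a pentasubstituted arene becomes a linear chain of two simple carbonyl building blocks, and the interflavan bond is an ordinary sp3–sp2 bond already in place. The forward reaction is a Dieckmann condensation that must give C- and not O-acylation and must leave the propargylic centre alone.

Chain 24 is cut between C3 and C4, giving malonic half acid 21 (activated as chloride 23) and the bis-silyl dienol ether 22 as a neutral acetoacetate γ-nucleophile. The neighbouring cut, C5–C6, would need a β-keto acid to be activated, and a cut made under basic enolate conditions would be quenched by the acidic malonyl hydrogen. The forward acylation must therefore run without base.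

Half acid 21 comes from Meldrum's acid derivative 20 by methanolysis, and 20 is cut at the alkyne–aryl bond into terminal alkyne 10 and aryl triflate 19. The arylation is done at the malonate stage, with no ketone in the molecule, so that no enol oxygen can cyclise onto the metal-activated alkyne. The forward step is a Sonogashira coupling.

Alkyne 10 is cut at the bond between C4 and the malonyl carbon, giving propargylic acetate 8 and Meldrum's acid 9. This is where C4 is set: both epimers of 8 pass through one planar copper allenylidene, and the chiral ligand chooses the face. Acetate 8 goes back through aldehyde 6, bromide 4, bromo alcohol 3 and pentabenzyl ether 2 to 1, so the lower unit keeps its two stereocentres from the chiral pool.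

Triflate 19 comes from phenol 18 and, by Dakin oxidation, from aldehyde 16. The diaryl ether of 16 is cut into phenol 13 and ortho-bromo aldehyde 15, whose formyl group activates the C–Br bond and later becomes the coupling handle. Phenol 13 derives from tert-butyl gallate 12 and gallic acid 11; bromide 15 derives from the commercial aldehyde 14. The tert-butyl ester is chosen because it alone survives the methoxide and hydroxide steps.

## Roads not taken

Alternative 1: The lower ring C and the macrocycle would be closed together. An ortho-quinone methide, generated on the lower ring-A phenol from formaldehyde and phenylboronic acid, adds across a Z-enol ester of the bridging gallate, forming C4a–C4, C4–C3 and O1–C2 and giving A1 directly (A1 is the same compound as 38). This is the most step-economic endgame of all: three bonds, two rings and the cis C2/C3 relation (from the Z geometry) in one operation, with no separate macrolactonisation and no stereocentre at the formaldehyde-derived C4. Its weak points are that enol esters are poor partners for quinone methides, that the cycloaddition must run through a 16-membered transition state at the temperature needed to release the quinone methide, and that the facial sense on the enol ester is controlled only by the distant upper unit. It also leaves the whole upper unit and the 4→8 bond to be made beforehand. The chosen plan is longer at the end and must close the lactone separately, which is a real disadvantage. What it sets against this is that each stereocentre is fixed in a reagent- or substrate-controlled step of a known type and that the lower unit comes intact from 1.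

Alternative 2: The lower ring A would be built on C4 by a Danheiser-type benzannulation between an alkynyl silyl ether on C4 and a cyclobutenone carrying the epoxide. This forms C8–C8a and C6–C7, and the new C8a phenol then opens the cis-epoxide at C2 to give A2. The idea is close to the chosen one (an A ring is grown on C4 so that the interflavan bond is never made by cation coupling). It is better in one respect: the benzannulation delivers a fully differentiated arene, whereas polyketide folding gives three free phenols that must be silylated and later benzylated. Against it stand the long synthesis of an epoxide-bearing cyclobutenone, a thermal cascade in the presence of an epoxide and a gallate, and the loss of the chiral pool for the lower unit, whose C2 and C3 would have to be made de novo. The chosen plan offers cheap two- and four-carbon building blocks, a simple base-mediated ring closure and a lower unit with its stereocentres already in place.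

Alternative 3: The lower ring C would be closed by gold catalysis. AuCl3/AgOTf activates a terminal epoxide of an aryl glycidyl-type ether and C4a of the lower phloroglucinol ring attacks its CH2 carbon, forming C4–C4a and giving A3. The reaction type is known for simple aryl glycidyl ethers, is catalytic, and needs few steps once the 4-aryl upper unit exists. In that respect it is shorter than the chosen plan. Its weak points are the prior construction of a hindered secondary benzylic aryl ether with defined C2 configuration next to an epoxide, the use of a strong Lewis acid on a molecule that already contains the acid-labile interflavan bond and an ionisable benzylic ether, and again a lower unit made de novo. It also presupposes the classical stereo- and regiochemical problem of making the 4→8 bond. The chosen plan pays with a longer sequence but forms that bond under catalyst control as a plain C–C bond before either upper ring exists.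

Key step: step 16

Abbreviations used in names: Fl = (2R,3R)-5,7-bis(benzyloxy)-3-[(tert-butyldimethylsilyl)oxy]-2-[3,4,5-tris(benzyloxy)phenyl]chroman-8-yl (the lower unit, attached through C8); ArB = 3,4,5-tris(benzyloxy)-2-[2,3-bis(benzyloxy)-5-(tert-butoxycarbonyl)phenoxy]phenyl (upper ring B carrying the bridging gallate as its tert-butyl ester).

Assumption: the facial sense of the chiral ketone (step 20) follows the accepted model for cis-β-substituted styrenes; if a model substrate shows the opposite sense, the catalyst antipode is used and nothing else changes. The enantiomer of the copper–pybox catalyst (step 6) is chosen, after a check on a model substrate, so that the 1S centre of 10 is formed.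

## Steps

Step 1
Reactants: 1 (−)-epigallocatechin
Product: 2 5,7,3',4',5'-penta-O-benzyl-(−)-epigallocatechin
Conditions: BnBr, K2CO3, DMF, 0 °C → rt, argon
Reagents that add atoms: benzyl bromide, BrCc1ccccc1
Why: Williamson O-benzylation of the five phenols; the secondary alcohol is not deprotonated by K2CO3, and low temperature with exclusion of air should limit C-benzylation of ring A and base-induced C2 epimerisation.

Step 2
Reactants: 2 5,7,3',4',5'-penta-O-benzyl-(−)-epigallocatechin
Product: 3 8-bromo-5,7,3',4',5'-penta-O-benzyl-(−)-epigallocatechin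
Conditions: NBS, CH2Cl2, −78 °C → 0 °C
Reagents that add atoms: N-bromosuccinimide, BrN1C(=O)CCC1=O
Why: Electrophilic aromatic bromination; C8, flanked by O1 and the 7-benzyloxy group and para to the 5-benzyloxy group, is the preferred site in 5,7-dialkoxyflavans, so one equivalent at low temperature should spare C6 and ring B.

Step 3
Reactants: 3 8-bromo-5,7,3',4',5'-penta-O-benzyl-(−)-epigallocatechin
Product: 4 Fl–Br (the 3-O-tert-butyldimethylsilyl ether of 3)
Conditions: TBSCl, imidazole, DMF, rt
Reagents that add atoms: tert-butyldimethylsilyl chloride, CC(C)(C)[Si](C)(C)Cl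
Why: Standard silylation of the axial 3-hydroxyl; the silyl ether is chosen because it must survive organolithium, methoxide, hydroxide and mild acid and be removed by fluoride at the end.

Step 4
Reactants: 4 Fl–Br
Product: 6 Fl–CHO (the 8-carbaldehyde), via aryllithium Fl–Li 5 (not isolated)
Conditions: t-BuLi (2.1 equiv), THF, −78 °C; then DMF; aq NH4Cl
Reagents that add atoms: tert-butyllithium, [Li]C(C)(C)C (lithium of 5 only); N,N-dimethylformamide, CN(C)C=O
Why: Lithium–bromine exchange followed by Bouveault-type formylation; exchange at −78 °C is faster than any benzylic deprotonation, and the silyl and benzyl ethers are inert.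

Step 5
Reactants: 6 Fl–CHO
Product: 8 1-Fl-prop-2-yn-1-yl acetate (both epimers at the carbinol carbon), via bromomagnesium alkoxide 7 (not isolated)
Conditions: HC≡CMgBr, THF, 0 °C; then Ac2O, 0 °C → rt
Reagents that add atoms: ethynylmagnesium bromide, C#C[Mg]Br; acetic anhydride, CC(=O)OC(C)=O
Why: 1,2-Addition of the alkynyl Grignard reagent and acetylation of the magnesium alkoxide in the same flask avoid handling the very ionisable 2,6-dioxygenated benzylic propargylic alcohol; the carbinol centre is deliberately formed as both epimers because the next step erases it.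

Step 6
Reactants: 8 1-Fl-prop-2-yn-1-yl acetate; 9 Meldrum's acid (2,2-dimethyl-1,3-dioxane-4,6-dione)
Product: 10 5-[(1S)-1-Fl-prop-2-yn-1-yl]-2,2-dimethyl-1,3-dioxane-4,6-dione
Conditions: Cu(MeCN)4BF4 (5 mol %), Ph-pybox (6 mol %, the enantiomer that furnishes (1S)-10), i-Pr2NEt, MeOH/THF, −20 °C
Reagents that add atoms: none
Why: Copper-catalysed asymmetric propargylic substitution: the monovalent copper acetylide of either epimer of 8 loses acetate to one planar copper allenylidene, and the pybox ligand decides which face of its γ-carbon the ammonium enolate of the compact, acidic cyclic malonate attacks, so the 1S centre (the future 4R of the flavan) is set by the catalyst and not by the remote lower-unit centres. A ketone-free malonate is used so that no enol oxygen can later add to the alkyne.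

Step 7
Reactants: 11 gallic acid
Product: 12 tert-butyl 3,4,5-trihydroxybenzoate
Conditions: O-tert-butyl-N,N'-diisopropylisourea, THF, rt → 40 °C
Reagents that add atoms: O-tert-butyl-N,N'-diisopropylisourea, CC(C)NC(=NC(C)C)OC(C)(C)C
Why: Esterification by the isourea starts with protonation of the reagent by the carboxylic acid, so the much less acidic phenols should stay free; the tert-butyl ester is the one ester that survives the methoxide and hydroxide steps ahead.

Step 8
Reactants: 12 tert-butyl 3,4,5-trihydroxybenzoate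
Product: 13 tert-butyl 3,4-bis(benzyloxy)-5-hydroxybenzoate
Conditions: BnBr (2.05 equiv), K2CO3, DMF, 0 °C → rt
Reagents that add atoms: benzyl bromide, BrCc1ccccc1
Why: Williamson benzylation with limiting reagent: the 4-hydroxyl para to the ester is the most acidic and reacts first, then one of the two equivalent flanking hydroxyls, so the 3,4-dibenzyl ether should be the main product and is separated from mono- and tribenzyl ethers.

Step 9
Reactants: 14 3,4,5-tris(benzyloxy)benzaldehyde
Product: 15 2-bromo-3,4,5-tris(benzyloxy)benzaldehyde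
Conditions: NBS, MeCN, rt
Reagents that add atoms: N-bromosuccinimide, BrN1C(=O)CCC1=O
Why: Electrophilic bromination at one of the two equivalent free ring positions, which the ortho and para benzyloxy groups activate despite the formyl group.

Step 10
Reactants: 13 tert-butyl 3,4-bis(benzyloxy)-5-hydroxybenzoate; 15 2-bromo-3,4,5-tris(benzyloxy)benzaldehyde
Product: 16 ArB–CHO, tert-butyl 3,4-bis(benzyloxy)-5-[2,3,4-tris(benzyloxy)-6-formylphenoxy]benzoate
Conditions: CuI (20 mol %), N,N-dimethylglycine hydrochloride, Cs2CO3, 1,4-dioxane, 100 °C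
Reagents that add atoms: none
Why: Ullmann-type C–O coupling with a monovalent copper/amino acid catalyst; the ortho formyl group activates the hindered C–Br bond, and neither partner carries another reactive halide or an enolisable position.

Step 11
Reactants: 16 ArB–CHO
Product: 18 ArB–OH (the phenol in place of the formyl group), via aryl formate 17 (not isolated)
Conditions: mCPBA, CH2Cl2, 0 °C → rt; then K2CO3 (cat.), MeOH, rt
Reagents that add atoms: 3-chloroperbenzoic acid, OOC(=O)c1cccc(Cl)c1
Why: Dakin (Baeyer–Villiger-type) oxidation: the electron-rich aryl group, with para benzyloxy and ortho aryloxy donors, migrates in preference to hydride, and the resulting formate is cleaved by mild methanolysis without touching the tert-butyl ester.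

Step 12
Reactants: 18 ArB–OH
Product: 19 ArB–OTf, the aryl trifluoromethanesulfonate of 18
Conditions: Tf2O, pyridine, CH2Cl2, 0 °C
Reagents that add atoms: trifluoromethanesulfonic anhydride, FC(F)(F)S(=O)(=O)OS(=O)(=O)C(F)(F)F
Why: Sulfonylation of the phenol places a cross-coupling handle exactly on C1' of the future ring B.

Step 13
Reactants: 10 5-[(1S)-1-Fl-prop-2-yn-1-yl]-2,2-dimethyl-1,3-dioxane-4,6-dione; 19 ArB–OTf
Product: 20 5-[(1S)-1-Fl-3-ArB-prop-2-yn-1-yl]-2,2-dimethyl-1,3-dioxane-4,6-dione
Conditions: Pd(PPh3)2Cl2 (5 mol %), CuI (10 mol %), Bu4NI, Et3N, DMF, 60 °C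
Reagents that add atoms: none
Why: Sonogashira coupling of the terminal alkyne with the aryl triflate; the Meldrum's acid unit is present as its unreactive triethylammonium enolate and has no ketone oxygen to cyclise onto the metal-activated alkyne, and the propargylic centre is not acidic enough to be touched by triethylamine.

Step 14
Reactants: 20 5-[(1S)-1-Fl-3-ArB-prop-2-yn-1-yl]-2,2-dimethyl-1,3-dioxane-4,6-dione
Product: 21 (3S)-3-Fl-2-(methoxycarbonyl)-5-ArB-pent-4-ynoic acid (both C2 epimers)
Conditions: MeOH/toluene, 80 °C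
Reagents that add atoms: methanol, CO
Why: Thermal alcoholysis of a 5-monosubstituted Meldrum's acid opens the ring with loss of acetone and gives the malonic half ester under neutral conditions, below the temperature at which such half acids decarboxylate; the new C2 centre is irrelevant because it later becomes aromatic.

Step 15
Reactants: 21 (3S)-3-Fl-2-(methoxycarbonyl)-5-ArB-pent-4-ynoic acid; 22 1-methoxy-1,3-bis(trimethylsilyloxy)buta-1,3-diene
Product: 24 dimethyl 2-[(1S)-1-Fl-3-ArB-prop-2-yn-1-yl]-3,5-dioxoheptanedioate (both C2 epimers), via acid chloride 23 (not isolated)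
Conditions: 1-chloro-N,N,2-trimethylprop-1-en-1-amine, CH2Cl2, 0 °C → rt; then 22, CH2Cl2, −78 °C → rt; aq NH4Cl
Reagents that add atoms: 1-chloro-N,N,2-trimethylprop-1-en-1-amine, CC(C)=C(Cl)N(C)C (chlorine of 23 only)
Why: The chloroenamine makes the acid chloride without liberating HCl, so the silyl ether, tert-butyl ester and benzyl ethers are safe. The terminal carbon of the bis-silyl dienol ether, a neutral acetoacetate γ-anion equivalent, is then C-acylated (Mukaiyama-type vinylogous acylation) to give the 3,5-dioxo diester after hydrolytic work-up. No base is present, so the acidic malonyl hydrogen can neither quench the nucleophile nor form a ketene.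

Step 16
Reactants: 24 dimethyl 2-[(1S)-1-Fl-3-ArB-prop-2-yn-1-yl]-3,5-dioxoheptanedioate
Product: 25 methyl 3-[(1R)-1-Fl-3-ArB-prop-2-yn-1-yl]-2,4,6-trihydroxybenzoate
Conditions: Mg(OMe)2 (4 equiv), MeOH/THF, rt → 50 °C; 1 M HCl work-up
Reagents that add atoms: none
Why: Dieckmann (intramolecular Claisen) condensation: Mg(OMe)2 deprotonates the chain at C4 and C6 (the substituted, hindered C2 is the least acidic position), so C1 stays an electrophilic ester while the magnesium-chelated C6 enolate attacks it; loss of methoxide gives the 2-substituted 6-carbomethoxycyclohexane-1,3,5-trione, which tautomerises irreversibly to the phloroglucinol carboxylate. The closest known reaction types are the alkoxide-mediated cyclisation of 3,5-dioxopimelates and malonate/3-oxoglutarate adducts to phloroglucinol carboxylates and the magnesium methoxide Claisen cyclisation of 3,5,7-triketo esters to acylphloroglucinols. The ring closes in the allowed 6-(enolendo)-exo-trig mode, forming the bond between the ester-bearing carbon (future C8 or C6) and the carbonyl carbon next to C4a (future C8a or C5). No stereocentre is created: both C2 epimers of 24 converge because C2 becomes aromatic, and the C4 centre is untouched because its hydrogen is not α to a carbonyl (its descriptor changes from S to R by priority only). The selectivity needed is C- over O-acylation (attack of the C5 enolate oxygen on C1 would give a 4-hydroxy-2-pyranone); it is secured by the chelating magnesium enolate and by the methanolic medium, in which a lactone can reopen while the aromatic product cannot, and closure in the opposite sense (C2 onto C7) gives a non-aromatisable trione that reverts by retro-Claisen. The aryl alkyne is not activated by any metal here, so enolate oxygen should not add to it at 50 °C, and the tert-butyl benzoate and the silyl ether are inert to methoxide.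

Step 17
Reactants: 25 methyl 3-[(1R)-1-Fl-3-ArB-prop-2-yn-1-yl]-2,4,6-trihydroxybenzoate
Product: 26 methyl 3-[(1R,2Z)-1-Fl-3-ArB-prop-2-en-1-yl]-2,4,6-trihydroxybenzoate
Conditions: H2 (1 atm), Pd/CaCO3–Pb(OAc)2, quinoline, EtOAc, rt
Reagents that add atoms: none
Why: Lindlar semihydrogenation (syn delivery of hydrogen on poisoned palladium) gives the Z-alkene without hydrogenolysis of benzyl ethers; it is placed before the hydroxide step so that no hot phenoxide ever faces the alkyne.

Step 18
Reactants: 26 methyl 3-[(1R,2Z)-1-Fl-3-ArB-prop-2-en-1-yl]-2,4,6-trihydroxybenzoate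
Product: 28 2-[(1R,2Z)-1-Fl-3-ArB-prop-2-en-1-yl]benzene-1,3,5-triol, via trihydroxybenzoic acid 27 (not isolated)
Conditions: KOH, 1,4-dioxane/H2O, 80 °C, argon; then AcOH to pH 5, 50 °C
Reagents that add atoms: water, O (hydroxyl oxygen of 27 only)
Why: Saponification of the phloroglucinol carboxylate followed by protodecarboxylation of the 2,4,6-trihydroxybenzoic acid, which loses CO2 through its keto tautomer on gentle warming once acidified. The tert-butyl benzoate and the alkyl silyl ether resist aqueous hydroxide, and the ring-A polyanion disfavours deprotonation of the adjacent C4–H.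

Step 19
Reactants: 28 2-[(1R,2Z)-1-Fl-3-ArB-prop-2-en-1-yl]benzene-1,3,5-triol
Product: 29 tris(tert-butyldimethylsilyl) ether of 28 (all three phenols silylated; the methine descriptor becomes S by priority only)
Conditions: TBSOTf, 2,6-lutidine, CH2Cl2, 0 °C
Reagents that add atoms: tert-butyldimethylsilyl trifluoromethanesulfonate, CC(C)(C)[Si](C)(C)OS(=O)(=O)C(F)(F)F
Why: Silylation protects the oxidation-prone phloroglucinol during the epoxidation and makes ring A the bulkiest group on the allylic carbon, which is used for face control in the next step.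

Step 20
Reactants: 29 tris(tert-butyldimethylsilyl) ether of 28
Product: 30 (2S,3R)-2-ArB-3-[(S)-Fl{2,4,6-tris[(tert-butyldimethylsilyl)oxy]phenyl}methyl]oxirane
Conditions: L-glucose-derived antipode of Shi's N-aryl oxazolidinone ketone (30 mol %), KHSO5 (as Oxone), K2CO3–AcOH buffer, Bu4NHSO4, DME/dimethoxymethane–H2O, −10 °C
Reagents that add atoms: potassium peroxymonosulfate, [K+].[O-]S(=O)(=O)OO
Why: Shi asymmetric epoxidation of a cis-disubstituted aryl alkene by a chiral dioxirane: oxygen transfer is concerted, so the Z geometry is copied into the cis-epoxide, and the ketone antipode is chosen for the (2S,3R) epoxide. In the conformer that minimises A(1,3) strain (C4–H in the alkene plane) this is the face anti to the tris-silylated ring A, so substrate and reagent preferences should reinforce each other.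

Step 21
Reactants: 30 (2S,3R)-2-ArB-3-[(S)-Fl{2,4,6-tris[(tert-butyldimethylsilyl)oxy]phenyl}methyl]oxirane
Product: 32 (2R,3R,4R)-2-ArB-4-Fl-chromane-3,5,7-triol, via epoxy triol 31 (not isolated)
Conditions: TBAF, AcOH, THF, 0 °C; then PPTS (cat.), CH2Cl2, 0 °C → rt
Reagents that add atoms: none
Why: Buffered fluoride removes the three aryl silyl ethers much faster than the hindered secondary alkyl silyl ether. Mild acid then triggers 6-endo-tet opening of the epoxide at the benzylic carbon (activated by the electron-rich ring B) by either of the two equivalent ortho phenols with inversion, so the cis-epoxide becomes the 2,3-cis (2R,3R) flavan-3-ol with the C4 aryl group trans to both.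

Step 22
Reactants: 32 (2R,3R,4R)-2-ArB-4-Fl-chromane-3,5,7-triol
Product: 33 (2R,3R,4R)-5,7-bis(benzyloxy)-2-ArB-4-Fl-chroman-3-ol
Conditions: BnBr, K2CO3, DMF, 0 °C → rt
Reagents that add atoms: benzyl bromide, BrCc1ccccc1
Why: Williamson benzylation of the two phenols only; the hindered secondary hydroxyl is not alkylated under carbonate conditions, and with ring B fully etherified there is no quinone-methide pathway for C2 epimerisation.

Step 23
Reactants: 33 (2R,3R,4R)-5,7-bis(benzyloxy)-2-ArB-4-Fl-chroman-3-ol; 34 3,4,5-tris(benzyloxy)benzoic acid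
Product: 35 (2R,3R,4R)-5,7-bis(benzyloxy)-2-ArB-4-Fl-chroman-3-yl 3,4,5-tris(benzyloxy)benzoate
Conditions: DCC, DMAP, CH2Cl2, rt → 40 °C
Reagents that add atoms: none
Why: Steglich esterification, the usual way to galloylate the axial 3-hydroxyl of benzylated epi-series flavanols; C3 keeps its configuration because its C–O bond is not broken.

Step 24
Reactants: 35 (2R,3R,4R)-5,7-bis(benzyloxy)-2-ArB-4-Fl-chroman-3-yl 3,4,5-tris(benzyloxy)benzoate
Product: 37 seco acid (35 with the tert-butyl ester as free carboxylic acid and the lower 3-silyl ether as free hydroxyl), via trimethylsilyl ester 36 (not isolated)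
Conditions: TMSOTf, 2,6-lutidine, CH2Cl2, 0 °C; then HF·pyridine, THF, 0 °C → rt
Reagents that add atoms: trimethylsilyl trifluoromethanesulfonate, C[Si](C)(C)OS(=O)(=O)C(F)(F)F (silyl group of 36 only)
Why: Silyl triflate with lutidine cleaves the tert-butyl ester through the silyl ester with loss of isobutene under buffered, non-protic conditions that should spare the interflavan bond and the aryl benzyl ethers. HF·pyridine then removes the alkyl silyl ether and the silyl ester without the basicity of TBAF, which could cleave or shift the gallate.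

Step 25
Reactants: 37 seco acid
Product: 38 pentadeca-O-benzyl macrolactone (the fully benzylated target)
Conditions: 2-methyl-6-nitrobenzoic anhydride, DMAP, Et3N, toluene, 40 °C, slow addition (about 1 mM)
Reagents that add atoms: none
Why: Shiina macrolactonisation (carboxyl activation by the aromatic anhydride, acyl transfer by DMAP) at high dilution closes the 16-membered lactone; the seco acid has a single free hydroxyl, its ends are held near each other by the 4→8 bond and the diaryl ether, and the lower C3 keeps its configuration because only its O–H bond reacts.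

Step 26
Reactants: 38 pentadeca-O-benzyl macrolactone
Product: 39 CNP0601265.1
Conditions: H2 (1 atm), Pd(OH)2/C, THF/MeOH/H2O, rt
Reagents that add atoms: none
Why: Hydrogenolysis of the fifteen benzyl ethers, the usual last step for benzylated proanthocyanidin gallates; under these mild conditions the benzylic C2–O1 bonds, the interflavan bond and the esters should not be cleaved.

## Compound list

1 | (−)-epigallocatechin, (2R,3R)-2-(3,4,5-trihydroxyphenyl)chromane-3,5,7-triol | O[C@@H]1Cc2c(O)cc(O)cc2O[C@@H]1c1cc(O)c(O)c(O)c1 | starting material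
2 | (2R,3R)-5,7-bis(benzyloxy)-2-[3,4,5-tris(benzyloxy)phenyl]chroman-3-ol | O[C@@H]1Cc2c(OCc3ccccc3)cc(OCc3ccccc3)cc2O[C@@H]1c1cc(OCc3ccccc3)c(OCc3ccccc3)c(OCc3ccccc3)c1 | intermediate
3 | (2R,3R)-5,7-bis(benzyloxy)-8-bromo-2-[3,4,5-tris(benzyloxy)phenyl]chroman-3-ol | O[C@@H]1Cc2c(OCc3ccccc3)cc(OCc3ccccc3)c(Br)c2O[C@@H]1c1cc(OCc3ccccc3)c(OCc3ccccc3)c(OCc3ccccc3)c1 | intermediate
4 | Fl–Br, 3-O-tert-butyldimethylsilyl ether of 3 | CC(C)(C)[Si](C)(C)O[C@@H]1Cc2c(OCc3ccccc3)cc(OCc3ccccc3)c(Br)c2O[C@@H]1c1cc(OCc3ccccc3)c(OCc3ccccc3)c(OCc3ccccc3)c1 | intermediate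
5 | Fl–Li, 8-lithio species | CC(C)(C)[Si](C)(C)O[C@@H]1Cc2c(OCc3ccccc3)cc(OCc3ccccc3)c([Li])c2O[C@@H]1c1cc(OCc3ccccc3)c(OCc3ccccc3)c(OCc3ccccc3)c1 | intermediate (not isolated)
6 | Fl–CHO, 8-carbaldehyde | CC(C)(C)[Si](C)(C)O[C@@H]1Cc2c(OCc3ccccc3)cc(OCc3ccccc3)c(C=O)c2O[C@@H]1c1cc(OCc3ccccc3)c(OCc3ccccc3)c(OCc3ccccc3)c1 | intermediate
7 | bromomagnesium 1-Fl-prop-2-yn-1-olate (both epimers) | CC(C)(C)[Si](C)(C)O[C@@H]1Cc2c(OCc3ccccc3)cc(OCc3ccccc3)c(C(O[Mg]Br)C#C)c2O[C@@H]1c1cc(OCc3ccccc3)c(OCc3ccccc3)c(OCc3ccccc3)c1 | intermediate (not isolated)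
8 | 1-Fl-prop-2-yn-1-yl acetate (both epimers) | CC(C)(C)[Si](C)(C)O[C@@H]1Cc2c(OCc3ccccc3)cc(OCc3ccccc3)c(C(OC(C)=O)C#C)c2O[C@@H]1c1cc(OCc3ccccc3)c(OCc3ccccc3)c(OCc3ccccc3)c1 | intermediate
9 | Meldrum's acid, 2,2-dimethyl-1,3-dioxane-4,6-dione | CC1(C)OC(=O)CC(=O)O1 | starting material
10 | 5-[(1S)-1-Fl-prop-2-yn-1-yl]-2,2-dimethyl-1,3-dioxane-4,6-dione | CC1(C)OC(=O)C(C(=O)O1)[C@H](c5c6O[C@H](c7cc(OCc4ccccc4)c(OCc4ccccc4)c(OCc4ccccc4)c7)[C@H](O[Si](C)(C)C(C)(C)C)Cc6c(OCc4ccccc4)cc5OCc4ccccc4)C#C | intermediate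
11 | gallic acid | OC(=O)c1cc(O)c(O)c(O)c1 | starting material
12 | tert-butyl 3,4,5-trihydroxybenzoate | CC(C)(C)OC(=O)c1cc(O)c(O)c(O)c1 | intermediate
13 | tert-butyl 3,4-bis(benzyloxy)-5-hydroxybenzoate | CC(C)(C)OC(=O)c1cc(O)c(OCc2ccccc2)c(OCc2ccccc2)c1 | intermediate
14 | 3,4,5-tris(benzyloxy)benzaldehyde | O=Cc1cc(OCc2ccccc2)c(OCc2ccccc2)c(OCc2ccccc2)c1 | starting material
15 | 2-bromo-3,4,5-tris(benzyloxy)benzaldehyde | O=Cc1cc(OCc2ccccc2)c(OCc2ccccc2)c(OCc2ccccc2)c1Br | intermediate
16 | ArB–CHO, tert-butyl 3,4-bis(benzyloxy)-5-[2,3,4-tris(benzyloxy)-6-formylphenoxy]benzoate | O=Cc1cc(OCc4ccccc4)c(OCc4ccccc4)c(OCc4ccccc4)c1Oc1cc(cc(OCc4ccccc4)c1OCc4ccccc4)C(=O)OC(C)(C)C | intermediate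
17 | tert-butyl 3,4-bis(benzyloxy)-5-[2,3,4-tris(benzyloxy)-6-(formyloxy)phenoxy]benzoate | O=COc1cc(OCc4ccccc4)c(OCc4ccccc4)c(OCc4ccccc4)c1Oc1cc(cc(OCc4ccccc4)c1OCc4ccccc4)C(=O)OC(C)(C)C | intermediate (not isolated)
18 | ArB–OH, tert-butyl 3,4-bis(benzyloxy)-5-[2,3,4-tris(benzyloxy)-6-hydroxyphenoxy]benzoate | Oc1cc(OCc4ccccc4)c(OCc4ccccc4)c(OCc4ccccc4)c1Oc1cc(cc(OCc4ccccc4)c1OCc4ccccc4)C(=O)OC(C)(C)C | intermediate
19 | ArB–OTf, tert-butyl 3,4-bis(benzyloxy)-5-{2,3,4-tris(benzyloxy)-6-[(trifluoromethanesulfonyl)oxy]phenoxy}benzoate | O=S(=O)(Oc1cc(OCc4ccccc4)c(OCc4ccccc4)c(OCc4ccccc4)c1Oc1cc(cc(OCc4ccccc4)c1OCc4ccccc4)C(=O)OC(C)(C)C)C(F)(F)F | intermediate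
20 | 5-[(1S)-1-Fl-3-ArB-prop-2-yn-1-yl]-2,2-dimethyl-1,3-dioxane-4,6-dione | CC1(C)OC(=O)C(C(=O)O1)[C@H](c5c6O[C@H](c7cc(OCc4ccccc4)c(OCc4ccccc4)c(OCc4ccccc4)c7)[C@H](O[Si](C)(C)C(C)(C)C)Cc6c(OCc4ccccc4)cc5OCc4ccccc4)C#Cc1cc(OCc4ccccc4)c(OCc4ccccc4)c(OCc4ccccc4)c1Oc1cc(cc(OCc4ccccc4)c1OCc4ccccc4)C(=O)OC(C)(C)C | intermediate
21 | (3S)-3-Fl-2-(methoxycarbonyl)-5-ArB-pent-4-ynoic acid (both C2 epimers) | COC(=O)C(C(=O)O)[C@H](c5c6O[C@H](c7cc(OCc4ccccc4)c(OCc4ccccc4)c(OCc4ccccc4)c7)[C@H](O[Si](C)(C)C(C)(C)C)Cc6c(OCc4ccccc4)cc5OCc4ccccc4)C#Cc1cc(OCc4ccccc4)c(OCc4ccccc4)c(OCc4ccccc4)c1Oc1cc(cc(OCc4ccccc4)c1OCc4ccccc4)C(=O)OC(C)(C)C | intermediate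
22 | 1-methoxy-1,3-bis(trimethylsilyloxy)buta-1,3-diene | COC(O[Si](C)(C)C)=CC(=C)O[Si](C)(C)C | starting material
23 | methyl (3S)-2-(chlorocarbonyl)-3-Fl-5-ArB-pent-4-ynoate (both C2 epimers) | COC(=O)C(C(Cl)=O)[C@H](c5c6O[C@H](c7cc(OCc4ccccc4)c(OCc4ccccc4)c(OCc4ccccc4)c7)[C@H](O[Si](C)(C)C(C)(C)C)Cc6c(OCc4ccccc4)cc5OCc4ccccc4)C#Cc1cc(OCc4ccccc4)c(OCc4ccccc4)c(OCc4ccccc4)c1Oc1cc(cc(OCc4ccccc4)c1OCc4ccccc4)C(=O)OC(C)(C)C | intermediate (not isolated)
24 | dimethyl 2-[(1S)-1-Fl-3-ArB-prop-2-yn-1-yl]-3,5-dioxoheptanedioate (both C2 epimers, drawn as the triketo tautomer) | COC(=O)C(C(=O)CC(=O)CC(=O)OC)[C@H](c5c6O[C@H](c7cc(OCc4ccccc4)c(OCc4ccccc4)c(OCc4ccccc4)c7)[C@H](O[Si](C)(C)C(C)(C)C)Cc6c(OCc4ccccc4)cc5OCc4ccccc4)C#Cc1cc(OCc4ccccc4)c(OCc4ccccc4)c(OCc4ccccc4)c1Oc1cc(cc(OCc4ccccc4)c1OCc4ccccc4)C(=O)OC(C)(C)C | intermediate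
25 | methyl 3-[(1R)-1-Fl-3-ArB-prop-2-yn-1-yl]-2,4,6-trihydroxybenzoate | COC(=O)c1c(O)cc(O)c(c1O)[C@H](c5c6O[C@H](c7cc(OCc4ccccc4)c(OCc4ccccc4)c(OCc4ccccc4)c7)[C@H](O[Si](C)(C)C(C)(C)C)Cc6c(OCc4ccccc4)cc5OCc4ccccc4)C#Cc1cc(OCc4ccccc4)c(OCc4ccccc4)c(OCc4ccccc4)c1Oc1cc(cc(OCc4ccccc4)c1OCc4ccccc4)C(=O)OC(C)(C)C | intermediate
26 | methyl 3-[(1R,2Z)-1-Fl-3-ArB-prop-2-en-1-yl]-2,4,6-trihydroxybenzoate | COC(=O)c1c(O)cc(O)c(c1O)[C@H](c5c6O[C@H](c7cc(OCc4ccccc4)c(OCc4ccccc4)c(OCc4ccccc4)c7)[C@H](O[Si](C)(C)C(C)(C)C)Cc6c(OCc4ccccc4)cc5OCc4ccccc4)/C=C\c1cc(OCc4ccccc4)c(OCc4ccccc4)c(OCc4ccccc4)c1Oc1cc(cc(OCc4ccccc4)c1OCc4ccccc4)C(=O)OC(C)(C)C | intermediate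
27 | 3-[(1R,2Z)-1-Fl-3-ArB-prop-2-en-1-yl]-2,4,6-trihydroxybenzoic acid | OC(=O)c1c(O)cc(O)c(c1O)[C@H](c5c6O[C@H](c7cc(OCc4ccccc4)c(OCc4ccccc4)c(OCc4ccccc4)c7)[C@H](O[Si](C)(C)C(C)(C)C)Cc6c(OCc4ccccc4)cc5OCc4ccccc4)/C=C\c1cc(OCc4ccccc4)c(OCc4ccccc4)c(OCc4ccccc4)c1Oc1cc(cc(OCc4ccccc4)c1OCc4ccccc4)C(=O)OC(C)(C)C | intermediate (not isolated)
28 | 2-[(1R,2Z)-1-Fl-3-ArB-prop-2-en-1-yl]benzene-1,3,5-triol | Oc1cc(O)c(c(O)c1)[C@H](c5c6O[C@H](c7cc(OCc4ccccc4)c(OCc4ccccc4)c(OCc4ccccc4)c7)[C@H](O[Si](C)(C)C(C)(C)C)Cc6c(OCc4ccccc4)cc5OCc4ccccc4)/C=C\c1cc(OCc4ccccc4)c(OCc4ccccc4)c(OCc4ccccc4)c1Oc1cc(cc(OCc4ccccc4)c1OCc4ccccc4)C(=O)OC(C)(C)C | intermediate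
29 | tris(tert-butyldimethylsilyl) ether of 28, 1,3,5-tris[(tert-butyldimethylsilyl)oxy]-2-[(1S,2Z)-1-Fl-3-ArB-prop-2-en-1-yl]benzene | CC(C)(C)[Si](C)(C)Oc1cc(O[Si](C)(C)C(C)(C)C)c(c(O[Si](C)(C)C(C)(C)C)c1)[C@H](c5c6O[C@H](c7cc(OCc4ccccc4)c(OCc4ccccc4)c(OCc4ccccc4)c7)[C@H](O[Si](C)(C)C(C)(C)C)Cc6c(OCc4ccccc4)cc5OCc4ccccc4)/C=C\c1cc(OCc4ccccc4)c(OCc4ccccc4)c(OCc4ccccc4)c1Oc1cc(cc(OCc4ccccc4)c1OCc4ccccc4)C(=O)OC(C)(C)C | intermediate
30 | (2S,3R)-2-ArB-3-[(S)-Fl{2,4,6-tris[(tert-butyldimethylsilyl)oxy]phenyl}methyl]oxirane | CC(C)(C)[Si](C)(C)Oc1cc(O[Si](C)(C)C(C)(C)C)c(c(O[Si](C)(C)C(C)(C)C)c1)[C@H](c5c6O[C@H](c7cc(OCc4ccccc4)c(OCc4ccccc4)c(OCc4ccccc4)c7)[C@H](O[Si](C)(C)C(C)(C)C)Cc6c(OCc4ccccc4)cc5OCc4ccccc4)[C@H]3O[C@H]3c1cc(OCc4ccccc4)c(OCc4ccccc4)c(OCc4ccccc4)c1Oc1cc(cc(OCc4ccccc4)c1OCc4ccccc4)C(=O)OC(C)(C)C | intermediate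
31 | 2-{(R)-[(2R,3S)-3-ArB-oxiran-2-yl](Fl)methyl}benzene-1,3,5-triol | Oc1cc(O)c(c(O)c1)[C@H](c5c6O[C@H](c7cc(OCc4ccccc4)c(OCc4ccccc4)c(OCc4ccccc4)c7)[C@H](O[Si](C)(C)C(C)(C)C)Cc6c(OCc4ccccc4)cc5OCc4ccccc4)[C@H]3O[C@H]3c1cc(OCc4ccccc4)c(OCc4ccccc4)c(OCc4ccccc4)c1Oc1cc(cc(OCc4ccccc4)c1OCc4ccccc4)C(=O)OC(C)(C)C | intermediate (not isolated)
32 | (2R,3R,4R)-2-ArB-4-Fl-chromane-3,5,7-triol | O[C@@H]1[C@@H](c5c6O[C@H](c7cc(OCc4ccccc4)c(OCc4ccccc4)c(OCc4ccccc4)c7)[C@H](O[Si](C)(C)C(C)(C)C)Cc6c(OCc4ccccc4)cc5OCc4ccccc4)c3c(O)cc(O)cc3O[C@@H]1c1cc(OCc4ccccc4)c(OCc4ccccc4)c(OCc4ccccc4)c1Oc1cc(cc(OCc4ccccc4)c1OCc4ccccc4)C(=O)OC(C)(C)C | intermediate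
33 | (2R,3R,4R)-5,7-bis(benzyloxy)-2-ArB-4-Fl-chroman-3-ol | O[C@@H]1[C@@H](c5c6O[C@H](c7cc(OCc4ccccc4)c(OCc4ccccc4)c(OCc4ccccc4)c7)[C@H](O[Si](C)(C)C(C)(C)C)Cc6c(OCc4ccccc4)cc5OCc4ccccc4)c3c(OCc4ccccc4)cc(OCc4ccccc4)cc3O[C@@H]1c1cc(OCc4ccccc4)c(OCc4ccccc4)c(OCc4ccccc4)c1Oc1cc(cc(OCc4ccccc4)c1OCc4ccccc4)C(=O)OC(C)(C)C | intermediate
34 | 3,4,5-tris(benzyloxy)benzoic acid | OC(=O)c1cc(OCc2ccccc2)c(OCc2ccccc2)c(OCc2ccccc2)c1 | starting material
35 | (2R,3R,4R)-5,7-bis(benzyloxy)-2-ArB-4-Fl-chroman-3-yl 3,4,5-tris(benzyloxy)benzoate | O=C(O[C@@H]1[C@@H](c5c6O[C@H](c7cc(OCc4ccccc4)c(OCc4ccccc4)c(OCc4ccccc4)c7)[C@H](O[Si](C)(C)C(C)(C)C)Cc6c(OCc4ccccc4)cc5OCc4ccccc4)c3c(OCc4ccccc4)cc(OCc4ccccc4)cc3O[C@@H]1c1cc(OCc4ccccc4)c(OCc4ccccc4)c(OCc4ccccc4)c1Oc1cc(cc(OCc4ccccc4)c1OCc4ccccc4)C(=O)OC(C)(C)C)c1cc(OCc4ccccc4)c(OCc4ccccc4)c(OCc4ccccc4)c1 | intermediate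
36 | trimethylsilyl ester corresponding to 35 (tert-butyl replaced by trimethylsilyl) | O=C(O[C@@H]1[C@@H](c5c6O[C@H](c7cc(OCc4ccccc4)c(OCc4ccccc4)c(OCc4ccccc4)c7)[C@H](O[Si](C)(C)C(C)(C)C)Cc6c(OCc4ccccc4)cc5OCc4ccccc4)c3c(OCc4ccccc4)cc(OCc4ccccc4)cc3O[C@@H]1c1cc(OCc4ccccc4)c(OCc4ccccc4)c(OCc4ccccc4)c1Oc1cc(cc(OCc4ccccc4)c1OCc4ccccc4)C(=O)O[Si](C)(C)C)c1cc(OCc4ccccc4)c(OCc4ccccc4)c(OCc4ccccc4)c1 | intermediate (not isolated)
37 | seco acid: 3,4-bis(benzyloxy)-5-[2,3,4-tris(benzyloxy)-6-{(2R,3R,4R)-5,7-bis(benzyloxy)-4-[(2R,3R)-5,7-bis(benzyloxy)-3-hydroxy-2-(3,4,5-tris(benzyloxy)phenyl)chroman-8-yl]-3-[3,4,5-tris(benzyloxy)benzoyloxy]chroman-2-yl}phenoxy]benzoic acid | O=C(O[C@@H]1[C@@H](c5c6O[C@H](c7cc(OCc4ccccc4)c(OCc4ccccc4)c(OCc4ccccc4)c7)[C@H](O)Cc6c(OCc4ccccc4)cc5OCc4ccccc4)c3c(OCc4ccccc4)cc(OCc4ccccc4)cc3O[C@@H]1c1cc(OCc4ccccc4)c(OCc4ccccc4)c(OCc4ccccc4)c1Oc1cc(cc(OCc4ccccc4)c1OCc4ccccc4)C(=O)O)c1cc(OCc4ccccc4)c(OCc4ccccc4)c(OCc4ccccc4)c1 | intermediate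
38 | pentadeca-O-benzyl macrolactone (target with all fifteen phenols as benzyl ethers) | O=C(O[C@@H]1[C@@H]2c3c(OCc4ccccc4)cc(OCc4ccccc4)cc3O[C@@H]1c1cc(OCc4ccccc4)c(OCc4ccccc4)c(OCc4ccccc4)c1Oc1cc(cc(OCc4ccccc4)c1OCc4ccccc4)C(=O)O[C@@H]1Cc3c(OCc4ccccc4)cc(OCc4ccccc4)c2c3O[C@@H]1c1cc(OCc4ccccc4)c(OCc4ccccc4)c(OCc4ccccc4)c1)c1cc(OCc4ccccc4)c(OCc4ccccc4)c(OCc4ccccc4)c1 | intermediate
39 | CNP0601265.1 | O=C(O[C@@H]1[C@@H]2c3c(O)cc(O)cc3O[C@@H]1c1cc(O)c(O)c(O)c1Oc1cc(cc(O)c1O)C(=O)O[C@@H]1Cc3c(O)cc(O)c2c3O[C@@H]1c1cc(O)c(O)c(O)c1)c1cc(O)c(O)c(O)c1 | target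

Total step count: 26. Longest linear sequence: 20 steps (steps 1–6 and 13–26, from 1).

## Steps least certain to work

Step 16 (key step). The chain may close through oxygen instead of carbon (lactonisation of the C5 enolate onto the C1 ester), an enolate oxygen may add to the aryl alkyne, or the propargylic unit may isomerise towards an allene under base. The fallback exchanges reduction and ring formation. Compound 24 is semihydrogenated over Pd/CaCO3–Pb(OAc)2 to the Z-alkene analogue of 24 (alkyne semireduced, methine configuration unchanged) F1, which has no alkyne to trap an enolate or to isomerise. F1 is then cyclised with NaOMe in refluxing MeOH, where any pyranone is reopened by methanolysis and funnelled to the aromatic triol. The product is 26, where the route is rejoined.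

Step 6. The very electron-rich propargylic acetate may ionise outside the copper cycle (uncatalysed substitution or methanolysis without facial control), or the allenylidene may form or be attacked too slowly at the doubly ortho-substituted benzylic position. The fallback sets C4 by conjugate addition instead. Aldehyde 6 is condensed with 9 (Knoevenagel, pyrrolidinium acetate) to the arylidene Meldrum's acid F2. A rhodium-catalysed asymmetric conjugate alkynylation with (trimethylsilyl)acetylene (Rh(acac)(C2H4)2 with the matching antipode of DTBM-SEGPHOS, aqueous dioxane) gives the silylalkyne adduct F3 (10 with a trimethylsilyl group on the alkyne terminus). K2CO3 in MeOH removes the silyl group and returns 10.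

Step 10. Ether formation at a bromide flanked by a formyl and a benzyloxy group may be slow, with hydrodebromination or aldehyde degradation at 100 °C competing. The fallback changes the bond-forming event to an oxidative coupling at room temperature. Bromide 15 is converted by Miyaura borylation (bis(pinacolato)diboron, Pd(dppf)Cl2, KOAc) into the pinacol boronate of 3,4,5-tris(benzyloxy)benzaldehyde at C2 F4. Chan–Lam coupling of F4 with phenol 13 (Cu(OAc)2, pyridine, air, molecular sieves, rt) gives 16.

Step 20. The dioxirane may oxidise the electron-rich arenes or benzylic positions faster than the shielded alkene, and facial selection may be poor if catalyst and substrate preferences oppose each other. The fallback replaces epoxidation by dihydroxylation and invertive etherification. Alkene 29 is syn-dihydroxylated with OsO4/N-methylmorpholine N-oxide, which does not attack the arenes and should approach anti to the silylated ring A, giving the 2,3-diol of 29 F5. TBAF/AcOH removes the aryl silyl ethers to give the pentaol (phloroglucinol plus diol) F6. An intramolecular Mitsunobu etherification (PPh3, diisopropyl azodicarboxylate) displaces the benzylic hydroxyl with inversion and gives 32.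

Step 25. Intermolecular acylation (oligomers) may win, or the axial lower 3-hydroxyl, crowded by its C2 aryl group and the nearby gallate, may not be acylated. The fallback reverses the order of the two esterifications. Alcohol 33 is unmasked (TMSOTf/2,6-lutidine, then HF·pyridine) to the dihydroxy acid (33 with free carboxylic acid and free lower 3-hydroxyl) F7. F7 is lactonised under the same anhydride/DMAP high-dilution conditions without the bulky gallate in place; the upper 3-hydroxyl would have to close a strained 10-membered ring and should not compete. This gives the macrolactone with free upper 3-hydroxyl F8, which is galloylated with 34 (DCC, DMAP) to reach 38.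

## Further compounds

F1 | step 16 | Z-alkene analogue of 24, dimethyl 2-[(2Z)-1-Fl-3-ArB-prop-2-en-1-yl]-3,5-dioxoheptanedioate (methine configuration as in 24) | COC(=O)C(C(=O)CC(=O)CC(=O)OC)[C@H](c5c6O[C@H](c7cc(OCc4ccccc4)c(OCc4ccccc4)c(OCc4ccccc4)c7)[C@H](O[Si](C)(C)C(C)(C)C)Cc6c(OCc4ccccc4)cc5OCc4ccccc4)/C=C\c1cc(OCc4ccccc4)c(OCc4ccccc4)c(OCc4ccccc4)c1Oc1cc(cc(OCc4ccccc4)c1OCc4ccccc4)C(=O)OC(C)(C)C
F2 | step 6 | 5-(Fl-methylidene)-2,2-dimethyl-1,3-dioxane-4,6-dione | CC1(C)OC(=O)C(=Cc5c6O[C@H](c7cc(OCc4ccccc4)c(OCc4ccccc4)c(OCc4ccccc4)c7)[C@H](O[Si](C)(C)C(C)(C)C)Cc6c(OCc4ccccc4)cc5OCc4ccccc4)C(=O)O1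
F3 | step 6 | 5-[1-Fl-3-(trimethylsilyl)prop-2-yn-1-yl]-2,2-dimethyl-1,3-dioxane-4,6-dione (methine configuration as in 10) | CC1(C)OC(=O)C(C(=O)O1)[C@H](c5c6O[C@H](c7cc(OCc4ccccc4)c(OCc4ccccc4)c(OCc4ccccc4)c7)[C@H](O[Si](C)(C)C(C)(C)C)Cc6c(OCc4ccccc4)cc5OCc4ccccc4)C#C[Si](C)(C)C
F4 | step 10 | 3,4,5-tris(benzyloxy)-2-(4,4,5,5-tetramethyl-1,3,2-dioxaborolan-2-yl)benzaldehyde | O=Cc1cc(OCc2ccccc2)c(OCc2ccccc2)c(OCc2ccccc2)c1B1OC(C)(C)C(C)(C)O1
F5 | step 20 | 2,3-diol of 29 (hydroxyls at the two former alkene carbons, configurations as the epoxide carbons of 30) | CC(C)(C)[Si](C)(C)Oc1cc(O[Si](C)(C)C(C)(C)C)c(c(O[Si](C)(C)C(C)(C)C)c1)[C@H](c5c6O[C@H](c7cc(OCc4ccccc4)c(OCc4ccccc4)c(OCc4ccccc4)c7)[C@H](O[Si](C)(C)C(C)(C)C)Cc6c(OCc4ccccc4)cc5OCc4ccccc4)[C@@H](O)[C@@H](O)c1cc(OCc4ccccc4)c(OCc4ccccc4)c(OCc4ccccc4)c1Oc1cc(cc(OCc4ccccc4)c1OCc4ccccc4)C(=O)OC(C)(C)C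
F6 | step 20 | pentaol: F5 with the three aryl silyl ethers removed | Oc1cc(O)c(c(O)c1)[C@H](c5c6O[C@H](c7cc(OCc4ccccc4)c(OCc4ccccc4)c(OCc4ccccc4)c7)[C@H](O[Si](C)(C)C(C)(C)C)Cc6c(OCc4ccccc4)cc5OCc4ccccc4)[C@@H](O)[C@@H](O)c1cc(OCc4ccccc4)c(OCc4ccccc4)c(OCc4ccccc4)c1Oc1cc(cc(OCc4ccccc4)c1OCc4ccccc4)C(=O)OC(C)(C)C
F7 | step 25 | dihydroxy acid: 33 with free carboxylic acid and free lower 3-hydroxyl | O[C@@H]1[C@@H](c5c6O[C@H](c7cc(OCc4ccccc4)c(OCc4ccccc4)c(OCc4ccccc4)c7)[C@H](O)Cc6c(OCc4ccccc4)cc5OCc4ccccc4)c3c(OCc4ccccc4)cc(OCc4ccccc4)cc3O[C@@H]1c1cc(OCc4ccccc4)c(OCc4ccccc4)c(OCc4ccccc4)c1Oc1cc(cc(OCc4ccccc4)c1OCc4ccccc4)C(=O)O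
F8 | step 25 | dodeca-O-benzyl macrolactone with free upper 3-hydroxyl (38 without the galloyl group) | O[C@@H]1[C@@H]2c3c(OCc4ccccc4)cc(OCc4ccccc4)cc3O[C@@H]1c1cc(OCc4ccccc4)c(OCc4ccccc4)c(OCc4ccccc4)c1Oc1cc(cc(OCc4ccccc4)c1OCc4ccccc4)C(=O)O[C@@H]1Cc3c(OCc4ccccc4)cc(OCc4ccccc4)c2c3O[C@@H]1c1cc(OCc4ccccc4)c(OCc4ccccc4)c(OCc4ccccc4)c1
A1 | alternative 1 | pentadeca-O-benzyl target (identical with 38) | O=C(O[C@@H]1[C@@H]2c3c(OCc4ccccc4)cc(OCc4ccccc4)cc3O[C@@H]1c1cc(OCc4ccccc4)c(OCc4ccccc4)c(OCc4ccccc4)c1Oc1cc(cc(OCc4ccccc4)c1OCc4ccccc4)C(=O)O[C@@H]1Cc3c(OCc4ccccc4)cc(OCc4ccccc4)c2c3O[C@@H]1c1cc(OCc4ccccc4)c(OCc4ccccc4)c(OCc4ccccc4)c1)c1cc(OCc4ccccc4)c(OCc4ccccc4)c(OCc4ccccc4)c1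
A2 | alternative 2 | benzylated 4→8 dimer with free lower 3-hydroxyl, 7-O-triisopropylsilyl ether on the lower unit and allyl ester on the bridging ring | O=C(O[C@@H]1[C@@H](c5c6O[C@H](c7cc(OCc4ccccc4)c(OCc4ccccc4)c(OCc4ccccc4)c7)[C@H](O)Cc6c(OCc4ccccc4)cc5O[Si](C(C)C)(C(C)C)C(C)C)c3c(OCc4ccccc4)cc(OCc4ccccc4)cc3O[C@@H]1c1cc(OCc4ccccc4)c(OCc4ccccc4)c(OCc4ccccc4)c1Oc1cc(cc(OCc4ccccc4)c1OCc4ccccc4)C(=O)OCC=C)c1cc(OCc4ccccc4)c(OCc4ccccc4)c(OCc4ccccc4)c1
A3 | alternative 3 | benzylated 4→8 dimer with free lower 3-hydroxyl and 2-(trimethylsilyl)ethyl ester on the bridging ring | O=C(O[C@@H]1[C@@H](c5c6O[C@H](c7cc(OCc4ccccc4)c(OCc4ccccc4)c(OCc4ccccc4)c7)[C@H](O)Cc6c(OCc4ccccc4)cc5OCc4ccccc4)c3c(OCc4ccccc4)cc(OCc4ccccc4)cc3O[C@@H]1c1cc(OCc4ccccc4)c(OCc4ccccc4)c(OCc4ccccc4)c1Oc1cc(cc(OCc4ccccc4)c1OCc4ccccc4)C(=O)OCC[Si](C)(C)C)c1cc(OCc4ccccc4)c(OCc4ccccc4)c(OCc4ccccc4)c1
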